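**Plan**

- Retrosynthesis: the two O–benzyl bonds and the 8-O–methyl bond are cut first. Ring C is then opened at C4a–C4 and O1–C2, leaving a ring A hydroxyquinone and an aroylketene that carries ring B.
- Enabling feature: C5 and C8 of ring A are para-oxygenated, so ring A can be carried as a 5,8-quinone. Its enolic hydroxyl (future O1) makes its only C–H carbon (future C4a) nucleophilic. After reduction, the hydrogen bond from 5-OH to the C4 carbonyl tells O5 and O8 apart.
- Forward order: ring A quinone (steps 1–4), ring B acyl donor (step 5), ring C closure (step 6), then reduction, 8-O-methylation and debenzylation (steps 7–9).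
- Stereochemistry: the target has no stereocentre, so none has to be set.

Key step: step 6

Assumption: the hydroxyquinone 7 is drawn as its 2-hydroxy-1,4-quinone tautomer and the acyl Meldrum's acid 10 as its enol, the forms expected to dominate. Flavone numbering (O1, C2–C4, C4a, C5–C8, C8a) is used for all bicyclic compounds.

**Step 1**
Reactants: 1 2,3,4-trimethoxybenzaldehyde
Product: 3 2,3,4-trimethoxyphenol, via aryl formate 2 (not isolated)
Conditions: 30% H2O2, H2SO4 (cat.), MeOH, rt
Reagents that add atoms: hydrogen peroxide, OO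
Why: In this acid-catalysed Dakin (Baeyer–Villiger type) oxidation the electron-rich aryl group should migrate to the peroxide oxygen, and the resulting formate is methanolysed in the same pot.

**Step 2**
Reactants: 3 2,3,4-trimethoxyphenol
Product: 4 2,3-dimethoxy-1,4-benzoquinone
Conditions: PhI(OAc)2, MeCN/H2O, 0 °C
Reagents that add atoms: water, O
Why: Oxidative demethylation of a para-methoxyphenol by a hypervalent iodine reagent: water should add at the methoxy-bearing para carbon of the oxidised phenol and the hemiketal then loses methanol to give the para-quinone.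

**Step 3**
Reactants: 4 2,3-dimethoxy-1,4-benzoquinone
Product: 5 5,6-dimethoxybenzene-1,2,4-triyl triacetate
Conditions: Ac2O, H2SO4 (cat.), rt to 40 °C
Reagents that add atoms: acetic anhydride, CC(=O)OC(C)=O
Why: Thiele–Winter acetoxylation, an acid-catalysed conjugate addition of acetate to the unsubstituted enedione followed by enolisation and acetylation; the two ring C–H positions of 4 are equivalent, so only one triacetate can form.

**Step 4**
Reactants: 5 5,6-dimethoxybenzene-1,2,4-triyl triacetate
Product: 7 2-hydroxy-5,6-dimethoxy-1,4-benzoquinone, via benzenetriol 6 (not isolated)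
Conditions: HCl, MeOH, reflux, N2; evaporate; then FeCl3, H2O, 0 °C
Reagents that add atoms: none
Why: Acid-catalysed transesterification should remove the three aryl acetates without touching the aryl methyl ethers, and FeCl3 dehydrogenation of the para-dihydroxy pair of the hydroxyhydroquinone leaves the third hydroxyl as the enolic OH of the quinone.

**Step 5**
Reactants: 8 3,4-bis(benzyloxy)benzoic acid; 9 2,2-dimethyl-1,3-dioxane-4,6-dione (Meldrum's acid)
Product: 10 5-{[3,4-bis(benzyloxy)phenyl](hydroxy)methylidene}-2,2-dimethyl-1,3-dioxane-4,6-dione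
Conditions: DCC, DMAP, CH2Cl2, 0 °C to rt; 1 M HCl wash
Reagents that add atoms: none
Why: Carbodiimide/DMAP activation of the acid (Steglich type) followed by C-acylation of the highly acidic Meldrum's acid is a standard route to acyl Meldrum's acids, and the benzyl ethers are inert to it.

**Step 6**
Reactants: 7 2-hydroxy-5,6-dimethoxy-1,4-benzoquinone; 10 5-{[3,4-bis(benzyloxy)phenyl](hydroxy)methylidene}-2,2-dimethyl-1,3-dioxane-4,6-dione
Product: 13 2-[3,4-bis(benzyloxy)phenyl]-6,7-dimethoxy-4H-chromene-4,5,8-trione, via aroylketene 11 (not isolated), via C-acyl triketone 12 (not isolated)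
Conditions: toluene, 100 °C, slow addition of 10 (1.3 equiv) to 7, Ar stream, 4 Å MS; then TsOH·H2O (cat.), 80 °C
Reagents that add atoms: none
Why: Proposed new method: at about 100 °C the acyl Meldrum's acid 10 should fragment with loss of acetone and CO2 to the aroylketene 11, whose ketene carbon is attacked by C3 of 7 (the future C4a, the β-carbon of a vinylogous acid), directly or by O-acylation followed by a 1,3-acyl shift, to give the chelated β-tricarbonyl compound 12 (bond C4a–C4). The enolic hydroxyl of 12 (future O1) should then add to the aryl ketone and water is lost under acid catalysis (bond O1–C2), so that ring C closes by a 6-exo-trig addition followed by dehydration, as in the last stage of a Baker–Venkataraman flavone synthesis. The closest known reaction type is the thermal annulation of acylketenes, released from acyl Meldrum's acids or dioxinones, with cyclic 1,3-diones and 4-hydroxycoumarins to fused 4-pyranones; a 2-hydroxy-1,4-benzoquinone has not been used as the enol partner. No stereocentre is formed. The step needs C-acylation over O-acylation and a single regiochemistry: 7 has one ring C–H and one hydroxyl, so only one annulation is possible, an O-acyl derivative of 7 is a vinylogous anhydride that can revert or rearrange to the chelated C-acyl compound as the thermodynamic sink, and slow addition of 10 keeps the ketene concentration low against its dimerisation.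

**Step 7**
Reactants: 13 2-[3,4-bis(benzyloxy)phenyl]-6,7-dimethoxy-4H-chromene-4,5,8-trione
Product: 14 2-[3,4-bis(benzyloxy)phenyl]-5,8-dihydroxy-6,7-dimethoxy-4H-chromen-4-one
Conditions: Na2S2O4, EtOAc/H2O, rt, Ar
Reagents that add atoms: none
Why: Dithionite reduction of a para-quinone to its hydroquinone is fast and should leave the pyranone enone, the methyl ethers and the benzyl ethers untouched.

**Step 8**
Reactants: 14 2-[3,4-bis(benzyloxy)phenyl]-5,8-dihydroxy-6,7-dimethoxy-4H-chromen-4-one
Product: 15 2-[3,4-bis(benzyloxy)phenyl]-5-hydroxy-6,7,8-trimethoxy-4H-chromen-4-one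
Conditions: MeI (1.1 equiv), K2CO3, degassed acetone, 40 °C, Ar (crude 14 used directly)
Reagents that add atoms: iodomethane, CI
Why: Williamson etherification should take place at the free 8-hydroxyl only, because the 5-hydroxyl is held in a strong hydrogen bond to the C4 carbonyl and is neither deprotonated nor alkylated under mild carbonate conditions.

**Step 9**
Reactants: 15 2-[3,4-bis(benzyloxy)phenyl]-5-hydroxy-6,7,8-trimethoxy-4H-chromen-4-one
Product: 16 sideritiflavone (5,3',4'-trihydroxy-6,7,8-trimethoxyflavone)
Conditions: H2 (1 atm), 10% Pd/C, EtOAc/MeOH, rt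
Reagents that add atoms: none
Why: Catalytic hydrogenolysis of aryl benzyl ethers should free the catechol at atmospheric pressure, conditions under which the flavone C2=C3 bond and the aryl methyl ethers are normally retained.

**Compound list**

1 | 2,3,4-trimethoxybenzaldehyde | COc1ccc(C=O)c(OC)c1OC | starting material
2 | 2,3,4-trimethoxyphenyl formate | COc1ccc(OC=O)c(OC)c1OC | intermediate
3 | 2,3,4-trimethoxyphenol | COc1ccc(O)c(OC)c1OC | intermediate
4 | 2,3-dimethoxy-1,4-benzoquinone | COC1=C(OC)C(=O)C=CC1=O | intermediate
5 | 5,6-dimethoxybenzene-1,2,4-triyl triacetate | COc1c(OC)c(OC(C)=O)c(OC(C)=O)cc1OC(C)=O | intermediate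
6 | 5,6-dimethoxybenzene-1,2,4-triol | COc1c(OC)c(O)c(O)cc1O | intermediate
7 | 2-hydroxy-5,6-dimethoxy-1,4-benzoquinone | COC1=C(OC)C(=O)C(O)=CC1=O | intermediate
8 | 3,4-bis(benzyloxy)benzoic acid | OC(=O)c1ccc(OCc2ccccc2)c(OCc2ccccc2)c1 | starting material
9 | 2,2-dimethyl-1,3-dioxane-4,6-dione (Meldrum's acid) | CC1(C)OC(=O)CC(=O)O1 | starting material
10 | 5-{[3,4-bis(benzyloxy)phenyl](hydroxy)methylidene}-2,2-dimethyl-1,3-dioxane-4,6-dione | CC1(C)OC(=O)C(=C(O)c2ccc(OCc3ccccc3)c(OCc3ccccc3)c2)C(=O)O1 | intermediate
11 | 3-[3,4-bis(benzyloxy)phenyl]-3-oxoprop-1-en-1-one (aroylketene) | O=C=CC(=O)c1ccc(OCc2ccccc2)c(OCc2ccccc2)c1 | intermediate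
12 | 3-{3-[3,4-bis(benzyloxy)phenyl]-3-oxopropanoyl}-2-hydroxy-5,6-dimethoxy-1,4-benzoquinone | COC1=C(OC)C(=O)C(C(=O)CC(=O)c2ccc(OCc3ccccc3)c(OCc3ccccc3)c2)=C(O)C1=O | intermediate
13 | 2-[3,4-bis(benzyloxy)phenyl]-6,7-dimethoxy-4H-chromene-4,5,8-trione | COC1=C(OC)C(=O)c2c(oc(-c3ccc(OCc4ccccc4)c(OCc4ccccc4)c3)cc2=O)C1=O | intermediate
14 | 2-[3,4-bis(benzyloxy)phenyl]-5,8-dihydroxy-6,7-dimethoxy-4H-chromen-4-one | COc1c(OC)c(O)c2c(=O)cc(-c3ccc(OCc4ccccc4)c(OCc4ccccc4)c3)oc2c1O | intermediate
15 | 2-[3,4-bis(benzyloxy)phenyl]-5-hydroxy-6,7,8-trimethoxy-4H-chromen-4-one | COc1c(OC)c(O)c2c(=O)cc(-c3ccc(OCc4ccccc4)c(OCc4ccccc4)c3)oc2c1OC | intermediate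
16 | sideritiflavone, 2-(3,4-dihydroxyphenyl)-5-hydroxy-6,7,8-trimethoxy-4H-chromen-4-one | COc1c(OC)c(O)c2c(=O)cc(-c3ccc(O)c(O)c3)oc2c1OC | target

**Step count**

Total: 9 steps. Longest linear sequence: 8 steps (steps 1–4 and 6–9, from 1 to 16).

**Steps most likely to fail**

Step 6 (proposed new method). The ketene may be used up by O-acylation that does not migrate to carbon, by self-dimerisation, or by addition at the methoxy-bearing quinone carbons. The fallback uses known chemistry, sets out from triacetate 5 and comes back at target 16; ring C is then built on an arene and the quinone stage is bypassed. Saponification and methylation in one pot (Me2SO4, NaOH, MeOH/H2O, N2) should give pentamethoxybenzene F1. Friedel–Crafts acetylation (AcCl, AlCl3, CH2Cl2), with cleavage of one ortho methoxyl through the aluminium chelate, should give 1-(2-hydroxy-3,4,5,6-tetramethoxyphenyl)ethanone F2. Claisen–Schmidt condensation with purchased 3,4-bis(benzyloxy)benzaldehyde (KOH, EtOH) should give (E)-3-[3,4-bis(benzyloxy)phenyl]-1-(2-hydroxy-3,4,5,6-tetramethoxyphenyl)prop-2-en-1-one F3. Oxidative cyclisation (I2 cat., DMSO, 120 °C) should give 2-[3,4-bis(benzyloxy)phenyl]-5,6,7,8-tetramethoxy-4H-chromen-4-one F4. BCl3 in CH2Cl2 (−78 to 0 °C) should then remove both benzyl groups and the chelated 5-O-methyl group and give 16.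

Step 8. Under base the hydroquinone can be re-oxidised by traces of air to the quinone, and alkylation may run on to O5. The fallback sets out from quinone 13 and comes back at 15; it avoids handling the free hydroquinone. Reductive acetylation (Zn, Ac2O, NaOAc) should give the air-stable 2-[3,4-bis(benzyloxy)phenyl]-6,7-dimethoxy-4-oxo-4H-chromene-5,8-diyl diacetate F5, which can be purified. K2CO3 and MeI in acetone/MeOH under Ar should then cleave both acetates by methanolysis and methylate the 8-phenoxide as it is released, while the 5-hydroxyl, once free, is held by its hydrogen bond to the C4 carbonyl.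

Step 3. Conjugate acetoxylation may be slow because two methoxy donors deactivate the quinone, and the strong acid may cleave the enol-ether-like methoxyls. The fallback sets out from quinone 4 and comes back at hydroxyquinone 7, replacing steps 3 and 4. Nucleophilic (Weitz–Scheffer) epoxidation of the unsubstituted C5=C6 bond (tBuOOH, DBU, CH2Cl2, 0 °C) should give cis-3,4-dimethoxy-7-oxabicyclo[4.1.0]hept-3-ene-2,5-dione F6. Opening of the epoxide through the enol (Et3N in CH2Cl2, or H2SO4 in AcOH) should isomerise it to 7.

**Further compounds**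

F1 | step 6 | pentamethoxybenzene | COc1cc(OC)c(OC)c(OC)c1OC
F2 | step 6 | 1-(2-hydroxy-3,4,5,6-tetramethoxyphenyl)ethanone | CC(=O)c1c(O)c(OC)c(OC)c(OC)c1OC
F3 | step 6 | (E)-3-[3,4-bis(benzyloxy)phenyl]-1-(2-hydroxy-3,4,5,6-tetramethoxyphenyl)prop-2-en-1-one | COc1c(OC)c(OC)c(C(=O)/C=C/c2ccc(OCc3ccccc3)c(OCc3ccccc3)c2)c(O)c1OC
F4 | step 6 | 2-[3,4-bis(benzyloxy)phenyl]-5,6,7,8-tetramethoxy-4H-chromen-4-one | COc1c(OC)c(OC)c2c(=O)cc(-c3ccc(OCc4ccccc4)c(OCc4ccccc4)c3)oc2c1OC
F5 | step 8 | 2-[3,4-bis(benzyloxy)phenyl]-6,7-dimethoxy-4-oxo-4H-chromene-5,8-diyl diacetate | COc1c(OC)c(OC(C)=O)c2c(=O)cc(-c3ccc(OCc4ccccc4)c(OCc4ccccc4)c3)oc2c1OC(C)=O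
F6 | step 3 | cis-3,4-dimethoxy-7-oxabicyclo[4.1.0]hept-3-ene-2,5-dione (meso) | COC1=C(OC)C(=O)[C@@H]2O[C@@H]2C1=O
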